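The hexamer is cut at ring C, the one ring whose pattern a vinylketene–ynol ether benzannulation writes directly: oxygen on C1, C3 and C5, the CH2 bridges to rings B and D on C2 and C4, and a free C6 for the last butyryl group. One thermal operation joins an A–B methoxyalkyne to a 3-methoxycyclobutenone bearing rings D–E–F, makes two C–C bonds between them and closes ring C as a phenol. Both partners come from fully O-methylated benzylic bromides by Negishi coupling with (methoxyethynyl)zinc chloride, a reagent made in a step of its own; the D–E–F alkyne is then turned into the cyclobutenone with dichloroketene and zinc.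

Key step: step 17

Remark (lettering): rings run A (gem-dimethyl dienone) to F (C-methyl ring); ring C is numbered C1 (OH), C2 (CH2 to ring B), C3 (OMe), C4 (CH2 to ring D), C5 (OMe), C6 (H, later butyryl).
Remark (design): both alkynyl ethers are methyl ethers, because an ethyl alkynyl ether would lose ethene by a retro-ene reaction in the temperature range of the annulation; the bromides are alkynylated through zinc because they carry aryl ketones that a lithium acetylide would attack.
Assumption: double O-methylation of ring A (step 15) is taken to give the 3,5-di-O-methyl cross-conjugated dienone drawn for 24; a regioisomeric bis-enol ether would behave alike in steps 16–19 and give the same target in step 20.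

Step 1
Reactants: 1 1,3,5-trimethoxybenzene; 2 butyryl chloride
Product: 3 1-(2,4,6-trimethoxyphenyl)butan-1-one
Conditions: AlCl3, CH2Cl2, 0 °C
Reagents that add atoms: none
Why: Friedel–Crafts acylation of the electron-rich arene, which should stop at the mono-ketone because the AlCl3-bound acyl group deactivates the ring.

Step 2
Reactants: 3 1-(2,4,6-trimethoxyphenyl)butan-1-one
Product: 4 1-[3,5-bis(bromomethyl)-2,4,6-trimethoxyphenyl]butan-1-one
Conditions: (CH2O)n, 33% HBr in AcOH, 50 °C
Reagents that add atoms: paraformaldehyde (counted as formaldehyde), C=O; hydrogen bromide, Br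
Why: Blanc-type bromomethylation, in which the two equivalent free ring carbons, each between two methoxy groups and only weakly deactivated by the twisted ketone, should both be substituted.

Step 3
Reactants: 5 2,4,6-trimethoxytoluene; 2 butyryl chloride
Product: 6 1-(2,4,6-trimethoxy-3-methylphenyl)butan-1-one
Conditions: AlCl3, CH2Cl2, 0 °C
Reagents that add atoms: none
Why: Friedel–Crafts acylation at one of the two equivalent free ring carbons, so that only one product can form.

Step 4
Reactants: 6 1-(2,4,6-trimethoxy-3-methylphenyl)butan-1-one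
Product: 7 1-[3-(bromomethyl)-2,4,6-trimethoxy-5-methylphenyl]butan-1-one
Conditions: (CH2O)n, 33% HBr in AcOH, 40 °C
Reagents that add atoms: paraformaldehyde (counted as formaldehyde), C=O; hydrogen bromide, Br
Why: Blanc-type bromomethylation at the single unsubstituted ring carbon, which lies between two methoxy groups.

Step 5
Reactants: 7 1-[3-(bromomethyl)-2,4,6-trimethoxy-5-methylphenyl]butan-1-one; 3 1-(2,4,6-trimethoxyphenyl)butan-1-one
Product: 8 E-F diarylmethane
Conditions: 3 (3 equiv), NaHCO3, HFIP/CH2Cl2, 0 °C → rt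
Reagents that add atoms: none
Why: Friedel–Crafts benzylation in which HFIP ionises the doubly ortho-methoxylated benzylic bromide, the excess of 3 limits double alkylation, and NaHCO3 removes HBr so that the new bridge cannot equilibrate.

Step 6
Reactants: 8 E-F diarylmethane; 4 1-[3,5-bis(bromomethyl)-2,4,6-trimethoxyphenyl]butan-1-one
Product: 9 D-E-F benzylic bromide
Conditions: 4 (3 equiv), NaHCO3, HFIP/CH2Cl2, 0 °C → rt
Reagents that add atoms: none
Why: Friedel–Crafts benzylation at the only unsubstituted aromatic carbon of 8 (on ring E), with the excess of dibromide 4 favouring substitution of one bromide only.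

Step 7
Reactants: 10 chloroacetaldehyde dimethyl acetal
Product: 12 methoxyacetylene, via sodium methoxyacetylide 11 (not isolated)
Conditions: NaNH2 (3 equiv), liquid NH3, −33 °C; cold aqueous NaCl; distil into cold THF
Reagents that add atoms: none
Why: Twofold base-induced elimination (loss of HCl and of methanol) gives the sodium acetylide, which water protonates to the volatile alkyne.

Step 8
Reactants: 12 methoxyacetylene
Product: 14 (methoxyethynyl)zinc chloride (THF solution), via lithium methoxyacetylide 13 (not isolated)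
Conditions: n-BuLi, THF, −78 °C; ZnCl2 (THF), −78 → 0 °C; solution kept cold under argon, made afresh for each of the two couplings
Reagents that add atoms: zinc dichloride, Cl[Zn]Cl
Why: Deprotonation of the terminal alkyne followed by lithium-to-zinc transmetalation, the standard preparation of an alkynylzinc Negishi reagent, should give a nucleophile mild enough to leave ketones untouched.

Step 9
Reactants: 9 D-E-F benzylic bromide; 14 (methoxyethynyl)zinc chloride
Product: 15 D-E-F methyl ynol ether
Conditions: 14 (1.5 equiv), PdCl2(DPEphos) (5 mol%), THF, rt; basic work-up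
Reagents that add atoms: none
Why: Negishi coupling of an alkynylzinc chloride with a benzylic bromide under zerovalent palladium catalysis (the catalyst forms in the flask from PdCl2(DPEphos)), chosen because the zinc acetylide does not add to the three hindered aryl ketones.

Step 10
Reactants: 15 D-E-F methyl ynol ether; 16 trichloroacetyl chloride
Product: 18 D-E-F 4,4-dichloro-3-methoxycyclobutenone, via dichloroketene 17 (not isolated)
Conditions: activated Zn dust, DME/Et2O, rt
Reagents that add atoms: none
Why: [2+2] cycloaddition of dichloroketene with the ynol ether, whose nucleophilic carbon (bearing the benzylic CH2) bonds to the ketene carbonyl carbon and so places OMe at C3 and CCl2 at C4 of the cyclobutenone.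

Step 11
Reactants: 18 D-E-F 4,4-dichloro-3-methoxycyclobutenone
Product: 19 D-E-F 3-methoxycyclobutenone
Conditions: Zn dust, AcOH, TMEDA, MeOH, 0 °C → rt
Reagents that add atoms: none
Why: Reductive dechlorination of the α,α-dichloro ketone by zinc under buffered conditions, run in methanol so that any exchange at the vinylogous ester is degenerate.

Step 12
Reactants: 20 phloroglucinol; 2 butyryl chloride
Product: 21 1-(2,4,6-trihydroxyphenyl)butan-1-one
Conditions: AlCl3, PhNO2/CH2Cl2, 0 °C → rt
Reagents that add atoms: none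
Why: Friedel–Crafts acylation of phloroglucinol, which should stop after one acyl group because the chelated ketone deactivates the ring.

Step 13
Reactants: 21 1-(2,4,6-trihydroxyphenyl)butan-1-one
Product: 22 butyrylfilicinic acid
Conditions: MeI (2.2 equiv), NaOMe, MeOH, 0 °C → rt
Reagents that add atoms: iodomethane, CI
Why: Dearomative C-methylation of the phloroglucinol polyanion, in which the second methyl group enters the carbon that already carries the first and gives the gem-dimethyl trione, to be separated from isomeric C-methylation products.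

Step 14
Reactants: 22 butyrylfilicinic acid; 4 1-[3,5-bis(bromomethyl)-2,4,6-trimethoxyphenyl]butan-1-one
Product: 23 A-B benzylic bromide (ring A unprotected)
Conditions: 4 (3 equiv), NaHCO3, HFIP/CH2Cl2, 0 °C → rt; used at once
Reagents that add atoms: none
Why: C-Benzylation of a cyclic vinylogous acid at its only ring C–H under ionising, Friedel–Crafts-type conditions, where O-alkylation is reversible and drains to the C-alkyl product.

Step 15
Reactants: 23 A-B benzylic bromide (ring A unprotected)
Product: 24 A-B benzylic bromide (ring A as bis-methyl enol ether)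
Conditions: TMSCHN2, MeOH (5 equiv), CH2Cl2, 0 °C
Reagents that add atoms: (trimethylsilyl)diazomethane, C[Si](C)(C)C=[N+]=[N-]
Why: O-Methylation of the two acidic enols by a diazoalkane, with only a few equivalents of methanol so that the benzylic bromide is not solvolysed.

Step 16
Reactants: 24 A-B benzylic bromide (ring A as bis-methyl enol ether); 14 (methoxyethynyl)zinc chloride
Product: 25 A-B methyl ynol ether
Conditions: 14 (1.5 equiv), PdCl2(DPEphos) (5 mol%), THF, rt; basic work-up
Reagents that add atoms: none
Why: Negishi coupling of the alkynylzinc chloride with the benzylic bromide, the zinc reagent being too weak a nucleophile to attack the aryl ketone or the vinylogous esters of ring A.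

Step 17
Reactants: 25 A-B methyl ynol ether; 19 D-E-F 3-methoxycyclobutenone
Product: 30 protected hexamer phenol (ring C without butyryl), via vinylketene 26 (not isolated), via 4-vinylcyclobutenone 27 (not isolated), via dienylketene 28 (not isolated), via cyclohexadienone 29 (not isolated)
Conditions: 25 (1.2 equiv), toluene, 120 °C, sealed tube
Reagents that add atoms: none
Why: Heating opens cyclobutenone 19 by a four-electron electrocyclic reaction to vinylketene 26, which adds the electron-rich triple bond of 25 in a [2+2] cycloaddition to give 4-vinylcyclobutenone 27; a second four-electron opening gives dienylketene 28, whose six-electron electrocyclisation gives dienone 29, and tautomerisation gives phenol 30. The closest known reaction type is the Danheiser benzannulation of a cyclobutenone with an alkoxyalkyne, here with the less-tested 3-alkoxy cyclobutenone. Ring C is closed by the thermal disrotatory 6π electrocyclisation that joins the ketene carbon (C1) to the former ring CH2 (C6), after the two bonds between the fragments (C1–C2 and C3–C4) were made in the [2+2] step. No stereocentre is set, since the quaternary carbon of 27 becomes sp2 again in the next ring opening. The step needs regiocontrol in the [2+2] event, and the polarisation of the ynol ether secures it: its carbon bearing the CH2 of ring B is the nucleophilic one and bonds to the ketene carbonyl carbon, so the three oxygens of ring C end up on C1, C3 and C5. The methyl ynol ether has no β-hydrogen and so cannot fragment by a retro-ene reaction at this temperature, and its slight excess keeps the vinylketene from acylating the phenol that forms.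

Step 18
Reactants: 30 protected hexamer phenol (ring C without butyryl); 2 butyryl chloride
Product: 31 hexamer ring-C butanoate ester
Conditions: Et3N, DMAP (cat.), CH2Cl2, 0 °C
Reagents that add atoms: none
Why: Nucleophile-catalysed O-acylation (acyl transfer through the acylpyridinium ion) of the only free hydroxyl group in the molecule.

Step 19
Reactants: 31 hexamer ring-C butanoate ester
Product: 32 per-O-methylated target
Conditions: Sc(OTf)3 (10 mol%), toluene, 4 Å MS, 80 °C
Reagents that add atoms: none
Why: Lewis-acid-catalysed Fries rearrangement, in which the acyl group can only go to C6 of ring C, the one unsubstituted aromatic carbon in the molecule, ortho to the freed phenol and activated by both ring-C methoxy groups.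

Step 20
Reactants: 32 per-O-methylated target
Product: 33 CNP0309827.0 (target)
Conditions: BBr3 (excess), CH2Cl2, −78 °C → rt; H2O
Reagents that add atoms: none
Why: Lewis-acid ether cleavage in which BBr3 binds each ether oxygen and bromide removes the methyl group by SN2, the ethers next to carbonyl groups and the two vinylogous esters of ring A going first by chelation and the five twisted ethers following on warming.

Compound list
1 | 1,3,5-trimethoxybenzene | COc1cc(OC)cc(OC)c1 | starting material
2 | butyryl chloride (butanoyl chloride) | CCCC(=O)Cl | starting material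
3 | 1-(2,4,6-trimethoxyphenyl)butan-1-one | CCCC(=O)c1c(OC)cc(OC)cc1OC | intermediate
4 | 1-[3,5-bis(bromomethyl)-2,4,6-trimethoxyphenyl]butan-1-one | CCCC(=O)c1c(OC)c(CBr)c(OC)c(CBr)c1OC | intermediate
5 | 2,4,6-trimethoxytoluene | Cc1c(OC)cc(OC)cc1OC | starting material
6 | 1-(2,4,6-trimethoxy-3-methylphenyl)butan-1-one | CCCC(=O)c1c(OC)cc(OC)c(C)c1OC | intermediate
7 | 1-[3-(bromomethyl)-2,4,6-trimethoxy-5-methylphenyl]butan-1-one | CCCC(=O)c1c(OC)c(CBr)c(OC)c(C)c1OC | intermediate
8 | E-F diarylmethane: 1-{3-[(3-butanoyl-2,4,6-trimethoxy-5-methylphenyl)methyl]-2,4,6-trimethoxyphenyl}butan-1-one | CCCC(=O)c1c(OC)cc(OC)c(Cc2c(OC)c(C)c(OC)c(C(=O)CCC)c2OC)c1OC | intermediate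
9 | D-E-F benzylic bromide: ring D is a 5-butanoyl-2,4,6-trimethoxybenzene carrying CH2Br on C1 and a CH2 bridge on C3 to ring E; ring E is the same unit, bridged by CH2 to ring F (3-butanoyl-2,4,6-trimethoxy-5-methylphenyl) | BrCc4c(OC)c(Cc5c(OC)c(Cc6c(OC)c(C)c(OC)c(C(=O)CCC)c6OC)c(OC)c(C(=O)CCC)c5OC)c(OC)c(C(=O)CCC)c4OC | intermediate
10 | chloroacetaldehyde dimethyl acetal (2-chloro-1,1-dimethoxyethane) | COC(CCl)OC | starting material
11 | sodium methoxyacetylide | COC#[C-].[Na+] | intermediate
12 | methoxyacetylene (methoxyethyne) | COC#C | intermediate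
13 | lithium methoxyacetylide | [Li]C#COC | intermediate
14 | (methoxyethynyl)zinc chloride, handled as a THF solution | COC#C[Zn]Cl | intermediate
15 | D-E-F methyl ynol ether: as 9, with 3-methoxyprop-2-yn-1-yl (CH2–C≡C–OMe) in place of CH2Br | COC#CCc4c(OC)c(Cc5c(OC)c(Cc6c(OC)c(C)c(OC)c(C(=O)CCC)c6OC)c(OC)c(C(=O)CCC)c5OC)c(OC)c(C(=O)CCC)c4OC | intermediate
16 | trichloroacetyl chloride | O=C(Cl)C(Cl)(Cl)Cl | starting material
17 | dichloroketene | O=C=C(Cl)Cl | intermediate
18 | D-E-F 4,4-dichloro-3-methoxycyclobutenone: 4,4-dichloro-3-methoxycyclobut-2-en-1-one carrying the D-E-F benzyl group on C2 | O=C1C(Cl)(Cl)C(OC)=C1Cc4c(OC)c(Cc5c(OC)c(Cc6c(OC)c(C)c(OC)c(C(=O)CCC)c6OC)c(OC)c(C(=O)CCC)c5OC)c(OC)c(C(=O)CCC)c4OC | intermediate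
19 | D-E-F 3-methoxycyclobutenone: 3-methoxycyclobut-2-en-1-one carrying the D-E-F benzyl group on C2 | O=C1CC(OC)=C1Cc4c(OC)c(Cc5c(OC)c(Cc6c(OC)c(C)c(OC)c(C(=O)CCC)c6OC)c(OC)c(C(=O)CCC)c5OC)c(OC)c(C(=O)CCC)c4OC | intermediate
20 | phloroglucinol | Oc1cc(O)cc(O)c1 | starting material
21 | 1-(2,4,6-trihydroxyphenyl)butan-1-one | CCCC(=O)c1c(O)cc(O)cc1O | intermediate
22 | butyrylfilicinic acid: 2-butanoyl-3,5-dihydroxy-4,4-dimethylcyclohexa-2,5-dien-1-one | CCCC(=O)C1=C(O)C(C)(C)C(O)=CC1=O | intermediate
23 | A-B benzylic bromide, ring A unprotected: 2-butanoyl-6-{[3-(bromomethyl)-5-butanoyl-2,4,6-trimethoxyphenyl]methyl}-3,5-dihydroxy-4,4-dimethylcyclohexa-2,5-dien-1-one | CCCC(=O)C1=C(O)C(C)(C)C(O)=C(Cc2c(OC)c(CBr)c(OC)c(C(=O)CCC)c2OC)C1=O | intermediate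
24 | A-B benzylic bromide, ring A as bis-methyl enol ether: 2-butanoyl-6-{[3-(bromomethyl)-5-butanoyl-2,4,6-trimethoxyphenyl]methyl}-3,5-dimethoxy-4,4-dimethylcyclohexa-2,5-dien-1-one | CCCC(=O)C1=C(OC)C(C)(C)C(OC)=C(Cc2c(OC)c(CBr)c(OC)c(C(=O)CCC)c2OC)C1=O | intermediate
25 | A-B methyl ynol ether: as 24, with 3-methoxyprop-2-yn-1-yl in place of CH2Br | CCCC(=O)C1=C(OC)C(C)(C)C(OC)=C(Cc2c(OC)c(CC#COC)c(OC)c(C(=O)CCC)c2OC)C1=O | intermediate
26 | vinylketene from 19: 3-methoxybuta-1,3-dien-1-one carrying the D-E-F benzyl group on C2 | O=C=C(Cc4c(OC)c(Cc5c(OC)c(Cc6c(OC)c(C)c(OC)c(C(=O)CCC)c6OC)c(OC)c(C(=O)CCC)c5OC)c(OC)c(C(=O)CCC)c4OC)C(OC)=C | intermediate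
27 | 4-vinylcyclobutenone (racemic): 3-methoxycyclobut-2-en-1-one with the A-B benzyl group on C2 and, on the quaternary C4, the D-E-F benzyl group and a 1-methoxyvinyl group | CCCC(=O)C1=C(OC)C(C)(C)C(OC)=C(Cc2c(OC)c(CC3=C(OC)C(Cc4c(OC)c(Cc5c(OC)c(Cc6c(OC)c(C)c(OC)c(C(=O)CCC)c6OC)c(OC)c(C(=O)CCC)c5OC)c(OC)c(C(=O)CCC)c4OC)(C(OC)=C)C3=O)c(OC)c(C(=O)CCC)c2OC)C1=O | intermediate
28 | dienylketene: 3,5-dimethoxyhexa-1,3,5-trien-1-one with the A-B benzyl group on C2 and the D-E-F benzyl group on C4, ketene carbon and methoxyvinyl group cis across the C3=C4 bond | CCCC(=O)C1=C(OC)C(C)(C)C(OC)=C(Cc2c(OC)c(CC(=C=O)/C(OC)=C(/Cc4c(OC)c(Cc5c(OC)c(Cc6c(OC)c(C)c(OC)c(C(=O)CCC)c6OC)c(OC)c(C(=O)CCC)c5OC)c(OC)c(C(=O)CCC)c4OC)C(OC)=C)c(OC)c(C(=O)CCC)c2OC)C1=O | intermediate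
29 | cyclohexadienone: 3,5-dimethoxycyclohexa-2,4-dien-1-one with the A-B benzyl group on C2 and the D-E-F benzyl group on C4 (keto tautomer of 30) | CCCC(=O)C1=C(OC)C(C)(C)C(OC)=C(Cc2c(OC)c(CC3=C(OC)C(Cc4c(OC)c(Cc5c(OC)c(Cc6c(OC)c(C)c(OC)c(C(=O)CCC)c6OC)c(OC)c(C(=O)CCC)c5OC)c(OC)c(C(=O)CCC)c4OC)=C(OC)CC3=O)c(OC)c(C(=O)CCC)c2OC)C1=O | intermediate
30 | protected hexamer phenol: ring C is 3,5-dimethoxyphenol with the A-B benzyl group on C2, the D-E-F benzyl group on C4 and H on C6; all other oxygens as methyl ethers | CCCC(=O)C1=C(OC)C(C)(C)C(OC)=C(Cc2c(OC)c(Cc3c(O)cc(OC)c(Cc4c(OC)c(Cc5c(OC)c(Cc6c(OC)c(C)c(OC)c(C(=O)CCC)c6OC)c(OC)c(C(=O)CCC)c5OC)c(OC)c(C(=O)CCC)c4OC)c3OC)c(OC)c(C(=O)CCC)c2OC)C1=O | intermediate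
31 | hexamer ring-C butanoate ester: 30 with its phenol as the butanoate | CCCC(=O)C1=C(OC)C(C)(C)C(OC)=C(Cc2c(OC)c(Cc3c(OC(=O)CCC)cc(OC)c(Cc4c(OC)c(Cc5c(OC)c(Cc6c(OC)c(C)c(OC)c(C(=O)CCC)c6OC)c(OC)c(C(=O)CCC)c5OC)c(OC)c(C(=O)CCC)c4OC)c3OC)c(OC)c(C(=O)CCC)c2OC)C1=O | intermediate
32 | per-O-methylated target: 30 with butanoyl on C6 of ring C, ortho to the free phenol | CCCC(=O)C1=C(OC)C(C)(C)C(OC)=C(Cc2c(OC)c(Cc3c(O)c(C(=O)CCC)c(OC)c(Cc4c(OC)c(Cc5c(OC)c(Cc6c(OC)c(C)c(OC)c(C(=O)CCC)c6OC)c(OC)c(C(=O)CCC)c5OC)c(OC)c(C(=O)CCC)c4OC)c3OC)c(OC)c(C(=O)CCC)c2OC)C1=O | intermediate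
33 | CNP0309827.0 (achiral hexameric methylene-bridged acylphloroglucinol) | CCCC(=O)C1=C(O)C(C)(C)C(O)=C(Cc2c(O)c(Cc3c(O)c(Cc4c(O)c(Cc5c(O)c(Cc6c(O)c(C)c(O)c(C(=O)CCC)c6O)c(O)c(C(=O)CCC)c5O)c(O)c(C(=O)CCC)c4O)c(O)c(C(=O)CCC)c3O)c(O)c(C(=O)CCC)c2O)C1=O | target

Total step count: 20 steps.
Longest linear sequence: 11 steps (5 → 6 → 7 → 8 → 9 → 15 → 18 → 19 → 30 → 31 → 32 → 33; steps 3, 4, 5, 6, 9, 10, 11, 17, 18, 19, 20).

Steps most likely to fail

Step 17. The 3-methoxy group makes the cyclobutenone a vinylogous ester, so its electrocyclic opening may be slow. Long heating could then let the vinylketene acylate the phenol as it forms, or the crowded [2+2] addition could stall. The fallback builds ring C by Friedel–Crafts chemistry from a preformed phenol; it sets out from bromides 9 and 24 and returns at 30. Commercial 3,5-dimethoxyphenol (excess) would be benzylated with 9 in HFIP/CH2Cl2 over NaHCO3. Substitution para to the hydroxyl group, between the two methoxy groups, should give the 4-benzylated 3,5-dimethoxyphenol F1, to be separated from its ortho isomer. F1 would then be benzylated with 24 under the same conditions at one of its two equivalent ortho carbons, which gives 30.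

Step 20. The five non-chelated ethers may be cleaved incompletely, and long exposure to excess BBr3 may cause scission or exchange of the CH2 bridges or dehydrative ring closure between neighbouring phenols. The fallback unmasks in two stages with two different reagents, from 32 back to 33. BCl3 in CH2Cl2 at −78 → 0 °C should remove only the methyl groups next to carbonyl groups (by chelation) and the two vinylogous esters of ring A. This gives the partly unmasked hexamer F2, with one methoxy group left on each of rings B to F. These five twisted ethers would then be cleaved with iodotrimethylsilane made from TMSCl and NaI in MeCN, and aqueous work-up gives 33.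

Step 19. The Lewis acid may cause loss of the acyl group back to phenol 30, or exchange of the diarylmethane bridges, before the acyl group reaches C6. The fallback acylates the methyl ether intermolecularly, from 30 back to 33. Phenol 30 would be O-methylated (MeI, K2CO3, acetone) to the ring-C trimethyl ether F3. Friedel–Crafts acylation of F3 with butyryl chloride 2 and SnCl4 in CH2Cl2 at −78 → −20 °C, at the only unsubstituted aromatic carbon, should give the fully O-methylated hexamer F4. Exhaustive demethylation of F4 under the conditions of step 20 gives 33.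

Further compounds
F1 | step 17 | 3,5-dimethoxyphenol carrying the D-E-F benzyl group on C4 | Oc1cc(OC)c(Cc4c(OC)c(Cc5c(OC)c(Cc6c(OC)c(C)c(OC)c(C(=O)CCC)c6OC)c(OC)c(C(=O)CCC)c5OC)c(OC)c(C(=O)CCC)c4OC)c(OC)c1
F2 | step 20 | partly unmasked hexamer: target with one methyl ether left on each of rings B to F (the oxygen para to the butanoyl group) | CCCC(=O)C1=C(O)C(C)(C)C(O)=C(Cc2c(OC)c(Cc3c(O)c(C(=O)CCC)c(O)c(Cc4c(OC)c(Cc5c(OC)c(Cc6c(OC)c(C)c(O)c(C(=O)CCC)c6O)c(O)c(C(=O)CCC)c5O)c(O)c(C(=O)CCC)c4O)c3OC)c(O)c(C(=O)CCC)c2O)C1=O
F3 | step 19 | ring-C trimethyl ether: 30 with its phenol O-methylated | CCCC(=O)C1=C(OC)C(C)(C)C(OC)=C(Cc2c(OC)c(Cc3c(OC)cc(OC)c(Cc4c(OC)c(Cc5c(OC)c(Cc6c(OC)c(C)c(OC)c(C(=O)CCC)c6OC)c(OC)c(C(=O)CCC)c5OC)c(OC)c(C(=O)CCC)c4OC)c3OC)c(OC)c(C(=O)CCC)c2OC)C1=O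
F4 | step 19 | fully O-methylated hexamer: F3 with butanoyl on the free carbon of ring C | CCCC(=O)C1=C(OC)C(C)(C)C(OC)=C(Cc2c(OC)c(Cc3c(OC)c(C(=O)CCC)c(OC)c(Cc4c(OC)c(Cc5c(OC)c(Cc6c(OC)c(C)c(OC)c(C(=O)CCC)c6OC)c(OC)c(C(=O)CCC)c5OC)c(OC)c(C(=O)CCC)c4OC)c3OC)c(OC)c(C(=O)CCC)c2OC)C1=O
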